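## Retrosynthetic overview

1. Feature: with the side chain numbered C1' (ring-bound CH2) to C16', the only stereocentre C9' (CH–OH) is bonded directly to alkene carbon C10' and, through the single methylene C8', to alkene carbon C7'. C8'–C9' is therefore treated as a latent vinyl group set between two ready-made E alkenes.
2. Key disconnection: C9'–C10' and C7'–C8' are formed in one enantioselective palladium-catalysed three-component (conjunctive) coupling. The partners are an east alkenylboronate (C10'–C16'), vinyllithium (C8', C9') and a west alkenyl bromide (ring A, C1'–C7'); C9' is created as a C–B centre.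
3. East: 5-bromo-2-methylpent-2-ene, alkyne, methylalumination/iodination, boronate. West: 4-methoxy-2-methylphenol, aryl bromide, SN2' opening of 2-methyl-2-vinyloxirane (E C2'=C3'), allylic bromide, but-2-ynylation, hydrozirconation/bromination (E C6'=C7'–Br).
4. End game: C–B to C–OH with retention, then oxidative demethylation of ring A to the quinone.
5. Rings: none is closed. The six-membered carbocycle (ring A) comes from the phenol as a 2,5-dimethoxy-3-methylphenyl group and becomes the quinone in the last step.

Key step: step 11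

Assumption: the sense of induction of the ferrocenyl diphosphine is taken to be that its (Sp,Sp) antipode gives the (R) descriptor when the migrating group outranks the CH2 arm, so the (Rp,Rp) antipode, (Rp,Rp)-1,1'-bis[bis(4-methoxy-3,5-dimethylphenyl)phosphino]-2,2'-bis[(S)-α-(dimethylamino)benzyl]ferrocene, is written for the (S) centre; both antipodes are sold, and the sense is to be checked on the first batch through the Mosher esters of the carbinol obtained after C–B oxidation.

## Route

Step 1
Reactants: 1 5-bromo-2-methylpent-2-ene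
Product: 2 6-methylhept-5-en-1-yne
Conditions: LiC≡CH·H2NCH2CH2NH2, DMSO, 10 °C → rt
Reagents that add atoms: lithium acetylide ethylenediamine complex, [Li]C#C.NCCN
Why: SN2 alkylation of lithium acetylide by a primary bromide in DMSO is a standard terminal-alkyne synthesis, and the trisubstituted alkene is inert to it.

Step 2
Reactants: 2 6-methylhept-5-en-1-yne
Product: 4 (1E)-1-iodo-2,6-dimethylhepta-1,5-diene, via alkenyldimethylalane 3 (not isolated)
Conditions: Me3Al (2 equiv), Cp2ZrCl2 (0.25 equiv), CH2Cl2, rt; then I2, THF, −30 → 0 °C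
Reagents that add atoms: trimethylaluminium, C[Al](C)C; iodine, II
Why: Negishi zirconium-catalysed methylalumination adds CH3 and Al syn with Al on the terminal carbon, and iodinolysis of the C–Al bond with retention should give the E iodide, while the isolated trisubstituted alkene does not react.

Step 3
Reactants: 4 (1E)-1-iodo-2,6-dimethylhepta-1,5-diene
Product: 6 2-[(1E)-2,6-dimethylhepta-1,5-dien-1-yl]-4,4,5,5-tetramethyl-1,3,2-dioxaborolane, via alkenyllithium 5 (not isolated)
Conditions: t-BuLi (2 equiv), Et2O, −78 °C; then i-PrOBpin, −78 °C → rt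
Reagents that add atoms: 2-isopropoxy-4,4,5,5-tetramethyl-1,3,2-dioxaborolane, CC(C)OB1OC(C)(C)C(C)(C)O1
Why: Iodine–lithium exchange proceeds with retention of alkene geometry, and borylation of the alkenyllithium by the isopropoxyboronate should give the E alkenyl pinacol boronate.

Step 4
Reactants: 7 tetravinylstannane
Product: 8 vinyllithium
Conditions: n-BuLi, pentane, rt; solid collected under argon, washed, dissolved in THF and titrated
Reagents that add atoms: n-butyllithium, [Li]CCCC
Why: Tin–lithium exchange (transmetallation), driven by precipitation of vinyllithium from pentane, should give a halide-free reagent, which matters because halide slows step 11.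

Step 5
Reactants: 9 4-methoxy-2-methylphenol
Product: 10 2-bromo-4-methoxy-6-methylphenol
Conditions: Br2 (1.0 equiv), CH2Cl2, 0 °C
Reagents that add atoms: bromine, BrBr
Why: Electrophilic aromatic bromination is directed by the hydroxyl group to its only free ortho position, since its para position carries OMe and its other ortho position the methyl group.

Step 6
Reactants: 10 2-bromo-4-methoxy-6-methylphenol
Product: 11 1-bromo-2,5-dimethoxy-3-methylbenzene
Conditions: MeI, K2CO3, acetone, reflux
Reagents that add atoms: iodomethane, CI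
Why: Williamson O-methylation of the phenoxide masks ring A as the base-stable dimethyl ether of the hydroquinone.

Step 7
Reactants: 11 1-bromo-2,5-dimethoxy-3-methylbenzene; 12 2-methyl-2-vinyloxirane
Product: 14 (2E)-4-(2,5-dimethoxy-3-methylphenyl)-2-methylbut-2-en-1-ol, via arylmagnesium bromide 13 (not isolated)
Conditions: Mg, THF, reflux; then CuI (10 mol%), 12, THF, −30 → 0 °C; aq NH4Cl
Reagents that add atoms: none
Why: Grignard formation followed by copper-catalysed anti SN2' opening of the vinyl oxirane at its terminal vinyl carbon, through the s-trans conformer, should give mainly the E trisubstituted allylic alcohol (C1'–C4'), any Z isomer being removed by chromatography.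

Step 8
Reactants: 14 (2E)-4-(2,5-dimethoxy-3-methylphenyl)-2-methylbut-2-en-1-ol
Product: 15 1-[(2E)-4-bromo-3-methylbut-2-en-1-yl]-2,5-dimethoxy-3-methylbenzene
Conditions: PBr3 (0.4 equiv), Et2O, 0 °C; used crude
Reagents that add atoms: phosphorus tribromide, BrP(Br)Br
Why: Bromide displaces the phosphite ester of the primary allylic alcohol by SN2 at 0 °C, and the primary trisubstituted allylic bromide is also the thermodynamically preferred isomer, so no allylic transposition is expected.

Step 9
Reactants: 15 1-[(2E)-4-bromo-3-methylbut-2-en-1-yl]-2,5-dimethoxy-3-methylbenzene; 16 but-2-yne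
Product: 18 2,5-dimethoxy-3-methyl-1-[(2E)-3-methyloct-2-en-6-yn-1-yl]benzene, via but-2-ynyllithium 17 (not isolated)
Conditions: 16 (excess), n-BuLi, THF, −78 → 0 °C; then 15, −78 → 0 °C
Reagents that add atoms: none
Why: Propargylic lithiation of but-2-yne and SN2 alkylation of the primary allylic bromide through the CH2 terminus of the anion should form C4'–C5' and give the 2-alkyne, the fast substitution at −78 °C outrunning deprotonation at C1'.

Step 10
Reactants: 18 2,5-dimethoxy-3-methyl-1-[(2E)-3-methyloct-2-en-6-yn-1-yl]benzene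
Product: 20 1-[(2E,6E)-7-bromo-3-methylocta-2,6-dien-1-yl]-2,5-dimethoxy-3-methylbenzene, via alkenylzirconocene chloride 19 (not isolated)
Conditions: Cp2Zr(H)Cl (2.2 equiv), THF, rt → 50 °C; then NBS (2.2 equiv), 0 °C
Reagents that add atoms: N-bromosuccinimide, O=C1CCC(=O)N1Br
Why: Syn hydrozirconation of the alkyne, with excess hydride equilibrating zirconium to the less hindered methyl-bearing carbon C7', followed by bromination of the C–Zr bond with retention should give the 6E bromide (Br trans to C5', as needed for a 6E alkene after step 11); the alkyne reacts far faster than the trisubstituted alkene, and the C–Zr bond far faster than ring A.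

Step 11
Reactants: 6 2-[(1E)-2,6-dimethylhepta-1,5-dien-1-yl]-4,4,5,5-tetramethyl-1,3,2-dioxaborolane; 8 vinyllithium; 20 1-[(2E,6E)-7-bromo-3-methylocta-2,6-dien-1-yl]-2,5-dimethoxy-3-methylbenzene
Product: 22 2-[(2E,6E,9S,10E)-1-(2,5-dimethoxy-3-methylphenyl)-3,7,11,15-tetramethylhexadeca-2,6,10,14-tetraen-9-yl]-4,4,5,5-tetramethyl-1,3,2-dioxaborolane, via lithium alkenyl(vinyl)borate 21 (not isolated)
Conditions: 6, 8 (1.0 equiv), THF, 0 °C → rt; then 20, Pd(OAc)2 (3 mol%), (Rp,Rp)-1,1'-bis[bis(4-methoxy-3,5-dimethylphenyl)phosphino]-2,2'-bis[(S)-α-(dimethylamino)benzyl]ferrocene (3.6 mol%), NaOTf (2 equiv), THF, 60 °C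
Reagents that add atoms: none
Why: Vinyllithium 8 adds to the boron of 6 to give borate 21; oxidative addition of 20 to zerovalent palladium (formed from Pd(OAc)2 under the reaction conditions) gives a divalent palladium alkenyl, from which NaOTf strips bromide so that the cationic metal can bind the unsubstituted vinyl group of 21. Coordination triggers an anti 1,2-shift of the trisubstituted alkenyl group from boron to C9' while C8' bonds to palladium, and reductive elimination then joins C8' to C7'; both alkenyl groups keep their E geometry because migration and reductive elimination are stereoretentive at sp2 carbon. The closest known reaction type is the enantioselective conjunctive cross-coupling of bis(alkenyl)borates with C(sp2) electrophiles, which gives α-chiral allylic pinacol boronates; no ring is closed. C9' is set by catalyst control: the ferrocenyl diphosphine decides which face of the palladium-bound vinyl group receives the migrating carbon, here the face that leads to S. The step needs chemoselectivity between the two alkenyl groups on boron and between the 1,2-shift and direct transmetallation; the first is secured by the steric difference (the unhindered vinyl binds palladium, the hindered alkenyl migrates) and the second by the pinacol ester and the wide-bite-angle ligand. The base-sensitive benzylic allylic C1'–H is not at risk because no strong base is present once 21 has formed.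

Step 12
Reactants: 22 2-[(2E,6E,9S,10E)-1-(2,5-dimethoxy-3-methylphenyl)-3,7,11,15-tetramethylhexadeca-2,6,10,14-tetraen-9-yl]-4,4,5,5-tetramethyl-1,3,2-dioxaborolane
Product: 23 (2E,6E,9S,10E)-1-(2,5-dimethoxy-3-methylphenyl)-3,7,11,15-tetramethylhexadeca-2,6,10,14-tetraen-9-ol
Conditions: 3 M NaOH, 30% H2O2, THF, 0 °C → rt
Reagents that add atoms: hydrogen peroxide, OO
Why: Oxidation of the C–B bond by hydroperoxide involves a 1,2-shift of C9' from boron to oxygen with retention, so the (S) boronate should give the (S) allylic alcohol without allylic transposition.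

Step 13
Reactants: 23 (2E,6E,9S,10E)-1-(2,5-dimethoxy-3-methylphenyl)-3,7,11,15-tetramethylhexadeca-2,6,10,14-tetraen-9-ol
Product: 24 2-[(2E,6E,9S,10E)-9-hydroxy-3,7,11,15-tetramethylhexadeca-2,6,10,14-tetraen-1-yl]-6-methylcyclohexa-2,5-diene-1,4-dione
Conditions: (NH4)2Ce(NO3)6 (2.5 equiv), MeCN/H2O, 0 °C, short reaction time
Reagents that add atoms: water, O
Why: Oxidative demethylation of the 1,4-dimethoxyarene by tetravalent cerium, with water supplying the quinone oxygens and methanol leaving, is much faster at 0 °C than oxidation of the trisubstituted alkenes or the secondary alcohol, so C9' is untouched.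

## Compound list

1 | 5-bromo-2-methylpent-2-ene | CC(C)=CCCBr | starting material
2 | 6-methylhept-5-en-1-yne | CC(C)=CCCC#C | intermediate
3 | [(1E)-2,6-dimethylhepta-1,5-dien-1-yl]dimethylalane | CC(C)=CCC/C(C)=C/[Al](C)C | intermediate (not isolated)
4 | (1E)-1-iodo-2,6-dimethylhepta-1,5-diene | CC(C)=CCC/C(C)=C/I | intermediate
5 | [(1E)-2,6-dimethylhepta-1,5-dien-1-yl]lithium | CC(C)=CCC/C(C)=C/[Li] | intermediate (not isolated)
6 | 2-[(1E)-2,6-dimethylhepta-1,5-dien-1-yl]-4,4,5,5-tetramethyl-1,3,2-dioxaborolane | CC(C)=CCC/C(C)=C/B1OC(C)(C)C(C)(C)O1 | intermediate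
7 | tetravinylstannane | C=C[Sn](C=C)(C=C)C=C | starting material
8 | vinyllithium | [Li]C=C | intermediate
9 | 4-methoxy-2-methylphenol | COc1ccc(O)c(C)c1 | starting material
10 | 2-bromo-4-methoxy-6-methylphenol | COc1cc(C)c(O)c(Br)c1 | intermediate
11 | 1-bromo-2,5-dimethoxy-3-methylbenzene | COc1cc(C)c(OC)c(Br)c1 | intermediate
12 | 2-methyl-2-vinyloxirane (racemic) | CC1(C=C)CO1 | starting material
13 | (2,5-dimethoxy-3-methylphenyl)magnesium bromide | COc1cc(C)c(OC)c([Mg]Br)c1 | intermediate (not isolated)
14 | (2E)-4-(2,5-dimethoxy-3-methylphenyl)-2-methylbut-2-en-1-ol | OC/C(C)=C/Cc1cc(OC)cc(C)c1OC | intermediate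
15 | 1-[(2E)-4-bromo-3-methylbut-2-en-1-yl]-2,5-dimethoxy-3-methylbenzene | BrC/C(C)=C/Cc1cc(OC)cc(C)c1OC | intermediate
16 | but-2-yne | CC#CC | starting material
17 | but-2-yn-1-yllithium | [Li]CC#CC | intermediate (not isolated)
18 | 2,5-dimethoxy-3-methyl-1-[(2E)-3-methyloct-2-en-6-yn-1-yl]benzene | CC#CCC/C(C)=C/Cc1cc(OC)cc(C)c1OC | intermediate
19 | chlorobis(cyclopentadienyl)[(2E,6E)-8-(2,5-dimethoxy-3-methylphenyl)-6-methylocta-2,6-dien-2-yl]zirconium | C/C(=C\CC/C(C)=C/Cc1cc(OC)cc(C)c1OC)[Zr](Cl)(C1C=CC=C1)C1C=CC=C1 | intermediate (not isolated)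
20 | 1-[(2E,6E)-7-bromo-3-methylocta-2,6-dien-1-yl]-2,5-dimethoxy-3-methylbenzene (Br trans to C5') | C/C(Br)=C\CC/C(C)=C/Cc1cc(OC)cc(C)c1OC | intermediate
21 | lithium [(1E)-2,6-dimethylhepta-1,5-dien-1-yl](ethenyl)(2,3-dimethylbutane-2,3-diolato)borate | [Li+].CC(C)=CCC/C(C)=C/[B-]1(C=C)OC(C)(C)C(C)(C)O1 | intermediate (not isolated)
22 | 2-[(2E,6E,9S,10E)-1-(2,5-dimethoxy-3-methylphenyl)-3,7,11,15-tetramethylhexadeca-2,6,10,14-tetraen-9-yl]-4,4,5,5-tetramethyl-1,3,2-dioxaborolane | CC(C)=CCC/C(C)=C/[C@@H](B1OC(C)(C)C(C)(C)O1)C/C(C)=C/CC/C(C)=C/Cc1cc(OC)cc(C)c1OC | intermediate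
23 | (2E,6E,9S,10E)-1-(2,5-dimethoxy-3-methylphenyl)-3,7,11,15-tetramethylhexadeca-2,6,10,14-tetraen-9-ol | CC(C)=CCC/C(C)=C/[C@@H](O)C/C(C)=C/CC/C(C)=C/Cc1cc(OC)cc(C)c1OC | intermediate
24 | 2-[(2E,6E,9S,10E)-9-hydroxy-3,7,11,15-tetramethylhexadeca-2,6,10,14-tetraen-1-yl]-6-methylcyclohexa-2,5-diene-1,4-dione | CC(C)=CCC/C(C)=C/[C@@H](O)C/C(C)=C/CC/C(C)=C/CC1=CC(=O)C=C(C)C1=O | target

## Step count

Total step count: 13. Longest linear sequence: 9 steps (steps 5 to 13, from 4-methoxy-2-methylphenol).

## Steps most likely to fail

**Step 11.** Oxidative addition of the hindered trisubstituted alkenyl bromide may be slow. Direct transmetallation of either alkenyl group from boron (coupling without the 1,2-shift) could then compete, and facial control at C9' may be lower than with small electrophiles.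

Fallback: it sets out from 20. Bromine–lithium exchange (t-BuLi, Et2O, −78 °C) and opening of ethylene oxide in the presence of BF3·OEt2 should give (3E,7E)-9-(2,5-dimethoxy-3-methylphenyl)-3,7-dimethylnona-3,7-dien-1-ol F1. Dess–Martin periodinane buffered with NaHCO3 should give (3E,7E)-9-(2,5-dimethoxy-3-methylphenyl)-3,7-dimethylnona-3,7-dienal F2, used crude because its β,γ-alkene can move into conjugation. A catalytic enantioselective Nozaki–Hiyama–Kishi coupling of F2 with iodide 4 (CrCl2, NiCl2, chiral oxazoline sulfonamide ligand, Mn, Cp2ZrCl2, MeCN), run with the ligand antipode that sends the alkenyl group to the Re face of the aldehyde, comes back to the route at 23.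

**Step 9.** The ambident butynyl anion may bond through its methyl-bearing (allenyl) terminus, or act as a base on the benzylic allylic C1'–H of 15 with 1,4-loss of HBr.

Fallback: it sets out from 15. Alkylation of lithiated 1-(trimethylsilyl)propyne (n-BuLi, THF, −78 °C), a more stabilised anion whose silyl group blocks the allenyl terminus, should give [(5E)-7-(2,5-dimethoxy-3-methylphenyl)-5-methylhept-5-en-1-yn-1-yl]trimethylsilane F3. K2CO3 in MeOH should give 2,5-dimethoxy-3-methyl-1-[(2E)-3-methylhept-2-en-6-yn-1-yl]benzene F4. Deprotonation of the alkyne C–H (n-BuLi, THF, −78 °C) and MeI come back to the route at 18.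

**Step 10.** Migration of zirconium to C7' may stay incomplete, leaving the 6-bromo regioisomer, which would be hard to separate at this size; NBS may also attack ring A.

Fallback: the alkenyl bromide is made first on a small alkyne and ring A is attached last. It sets out from commercial pent-3-yn-1-ol (CC#CCCO) and from 11.
- Hydrozirconation/bromination (Cp2Zr(H)Cl, THF; NBS) should give (3E)-4-bromopent-3-en-1-ol F5, from which a regioisomer is easily removed.
- I2, PPh3 and imidazole should give (2E)-2-bromo-5-iodopent-2-ene F6.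
- LiC≡CH·H2NCH2CH2NH2 in DMSO should give (5E)-6-bromohept-5-en-1-yne F7.
- Methylalumination (Me3Al, Cp2ZrCl2), then n-BuLi and paraformaldehyde, should give (2E,6E)-7-bromo-3-methylocta-2,6-dien-1-ol F8.
- PBr3 should give (2E,6E)-1,7-dibromo-3-methylocta-2,6-diene F9.
- Copper-catalysed SN2 coupling of F9 at its primary allylic carbon with Grignard reagent 13 (from 11; CuI, THF, −30 °C) comes back to the route at 20.

## Further compounds

F1 | step 11 | (3E,7E)-9-(2,5-dimethoxy-3-methylphenyl)-3,7-dimethylnona-3,7-dien-1-ol | OCC/C(C)=C/CC/C(C)=C/Cc1cc(OC)cc(C)c1OC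
F2 | step 11 | (3E,7E)-9-(2,5-dimethoxy-3-methylphenyl)-3,7-dimethylnona-3,7-dienal | O=CC/C(C)=C/CC/C(C)=C/Cc1cc(OC)cc(C)c1OC
F3 | step 9 | [(5E)-7-(2,5-dimethoxy-3-methylphenyl)-5-methylhept-5-en-1-yn-1-yl]trimethylsilane | C[Si](C)(C)C#CCC/C(C)=C/Cc1cc(OC)cc(C)c1OC
F4 | step 9 | 2,5-dimethoxy-3-methyl-1-[(2E)-3-methylhept-2-en-6-yn-1-yl]benzene | C#CCC/C(C)=C/Cc1cc(OC)cc(C)c1OC
F5 | step 10 | (3E)-4-bromopent-3-en-1-ol | C/C(Br)=C\CCO
F6 | step 10 | (2E)-2-bromo-5-iodopent-2-ene | C/C(Br)=C\CCI
F7 | step 10 | (5E)-6-bromohept-5-en-1-yne | C/C(Br)=C\CCC#C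
F8 | step 10 | (2E,6E)-7-bromo-3-methylocta-2,6-dien-1-ol | C/C(Br)=C\CC/C(C)=C/CO
F9 | step 10 | (2E,6E)-1,7-dibromo-3-methylocta-2,6-diene | C/C(Br)=C\CC/C(C)=C/CBr
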